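**Retrosynthetic overview**
1. The strategy rests on the α-methyl-β-hydroxy ester at C1–C3: the lactone carbonyl C1 has the C2 methyl and the C3 hydroxyl syn to each other inside the only ring (28-membered, C1–C27 plus the ring oxygen). That is a propionate aldol retron, so the ring is opened at C2–C3 and not at O–C1, giving C3 aldehyde 42 with a 2-bromopropanoate on O27.
2. 42 comes from pentaene alcohol 38 (acylation of O27, unmasking and oxidation of C3); 38 comes from a Stille coupling at C17–C18 of vinyl iodide 24 (C3–C17) with tetraenylstannane 37 (C18–C28).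
3. 24 comes from a 1,5-anti boron aldol at C9–C10 between aldehyde 5 (C3–C9) and methyl ketone 16 (C10–C17), then syn reduction; 16 comes from an Evans syn aldol (C14–C15), a Claisen extension (C12–C13) and an anti reduction.
4. 37 comes from the cyclic sulfate of (2R,3R)-butane-2,3-diol and an enynyl acetylide (C25–C26), trans-hydroalumination, Takai iodo-olefination and a Stille coupling with (E)-1,2-bis(tributylstannyl)ethene.
5. Ring order: the single ring is closed in step 26; MOM cleavage and global desilylation follow.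

Key step: step 26

Remark: positions are numbered along the chain from C1 (lactone carbonyl) to C27 (carbon on the ring oxygen), C28 being its methyl; the target is 2S,3R,5S,9S,11S,13R,14R,15R,26R,27R with five E double bonds C16–C25 (TBS = tert-butyldimethylsilyl, MOM = methoxymethyl). Compounds 1, 6, 7, 11, 25, 27, 36, 39 and the allylborane of step 1 are taken as commercial.

**Fragment C3–C9**

Step 1
Reactants: 1 3-(tert-butyldimethylsilyloxy)propanal
Product: 3 (S)-1-(tert-butyldimethylsilyloxy)hex-5-en-3-ol, via diisopinocampheylborinate 2 (not isolated)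
Conditions: (−)-Ipc2B(allyl), Et2O, −78 °C; then NaOH, H2O2, 0 °C → rt
Reagents that add atoms: (−)-B-allyldiisopinocampheylborane, C=CCB([C@@H]1C[C@@H]2C[C@H]([C@H]1C)C2(C)C)[C@@H]1C[C@@H]2C[C@H]([C@H]1C)C2(C)C
Why: Brown allylboration, in which the reagent derived from (+)-α-pinene should deliver allyl through a chair six-membered transition state to the Si face of the aldehyde and so set C5 as S.

Step 2
Reactants: 3 (S)-1-(tert-butyldimethylsilyloxy)hex-5-en-3-ol
Product: 4 (S)-1-(tert-butyldimethylsilyloxy)-3-(methoxymethoxy)hex-5-ene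
Conditions: MOMCl, i-Pr2NEt, Bu4NI (cat.), CH2Cl2, 0 °C → rt
Reagents that add atoms: chloromethyl methyl ether, COCCl
Why: Base-mediated O-alkylation with the chloromethyl ether installs the chelating MOM group needed at C5 in the key step and leaves the silyl ether and alkene untouched.

Step 3
Reactants: 4 (S)-1-(tert-butyldimethylsilyloxy)-3-(methoxymethoxy)hex-5-ene
Product: 5 (S)-7-(tert-butyldimethylsilyloxy)-5-(methoxymethoxy)heptanal
Conditions: Rh(acac)(CO)2 (cat.), BIPHEPHOS (cat.), CO/H2 (1:1, 5 bar), THF, 60 °C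
Reagents that add atoms: carbon monoxide, [C-]#[O+]
Why: Rhodium-catalysed hydroformylation with a wide-bite-angle bisphosphite should be linear-selective on the terminal alkene and give the C9 aldehyde in one operation.

**Fragment C10–C17 and union to C3–C17**

Step 4
Reactants: 6 (S)-4-benzyl-3-propanoyloxazolidin-2-one; 7 3-(trimethylsilyl)prop-2-ynal
Product: 9 (4S)-4-benzyl-3-[(2S,3S)-3-hydroxy-2-methyl-5-(trimethylsilyl)pent-4-ynoyl]oxazolidin-2-one, via Z-dibutylboron enolate 8 (not isolated)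
Conditions: Bu2BOTf, Et3N, CH2Cl2, −78 → 0 °C; then 7, −78 → 0 °C; pH 7 buffer, MeOH, H2O2
Reagents that add atoms: none
Why: Evans syn aldol, in which the Z-boron enolate reacts through a chair Zimmerman–Traxler transition state on the face away from the benzyl group and should set C14 and C15 (syn) in the sense of the target.

Step 5
Reactants: 9 (4S)-4-benzyl-3-[(2S,3S)-3-hydroxy-2-methyl-5-(trimethylsilyl)pent-4-ynoyl]oxazolidin-2-one
Product: 10 (2S,3S)-3-hydroxy-N-methoxy-N,2-dimethyl-5-(trimethylsilyl)pent-4-ynamide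
Conditions: MeNH(OMe)·HCl, AlMe3, THF, −20 → 0 °C
Reagents that add atoms: N,O-dimethylhydroxylamine hydrochloride, CNOC.Cl
Why: Aluminium amide transamination of the β-hydroxy imide (Weinreb amide formation) removes the auxiliary under conditions that should not epimerise C14.

Step 6
Reactants: 10 (2S,3S)-3-hydroxy-N-methoxy-N,2-dimethyl-5-(trimethylsilyl)pent-4-ynamide; 11 N-methoxy-N-methylacetamide
Product: 13 (4S,5S)-5-hydroxy-N-methoxy-N,4-dimethyl-3-oxo-7-(trimethylsilyl)hept-6-ynamide, via lithium amide enolate 12 (not isolated)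
Conditions: 11, LiN(i-Pr)2 (excess), THF, −78 °C; then 10, −78 → −30 °C; NH4Cl (aq)
Reagents that add atoms: none
Why: Claisen-type acylation of an amide enolate by a Weinreb amide, whose metal-chelated adduct collapses only on work-up so that over-addition is avoided, the excess enolate first taking the free hydroxyl to its alkoxide.

Step 7
Reactants: 13 (4S,5S)-5-hydroxy-N-methoxy-N,4-dimethyl-3-oxo-7-(trimethylsilyl)hept-6-ynamide
Product: 14 (3R,4R,5S)-3,5-dihydroxy-N-methoxy-N,4-dimethyl-7-(trimethylsilyl)hept-6-ynamide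
Conditions: Me4NBH(OAc)3, MeCN/AcOH, −30 → −20 °C
Reagents that add atoms: none
Why: Evans–Saksena reduction, in which the C15 hydroxyl binds boron and hydride is delivered intramolecularly through a chair transition state, should give the 13,15-anti diol and set C13.

Step 8
Reactants: 14 (3R,4R,5S)-3,5-dihydroxy-N-methoxy-N,4-dimethyl-7-(trimethylsilyl)hept-6-ynamide
Product: 15 N-methoxy-N-methyl-2-[(2R,4R,5R,6S)-2-(4-methoxyphenyl)-5-methyl-6-(trimethylsilylethynyl)-1,3-dioxan-4-yl]acetamide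
Conditions: 4-MeOC6H4CH(OMe)2, PPTS (cat.), CH2Cl2, rt
Reagents that add atoms: 4-methoxybenzaldehyde dimethyl acetal, COc1ccc(C(OC)OC)cc1
Why: Acid-catalysed transacetalisation under thermodynamic control (aryl equatorial, cis to the C13 side chain) masks the diol and makes O13 the alkyl-acetal oxygen that directs the aldol of step 10.

Step 9
Reactants: 15 N-methoxy-N-methyl-2-[(2R,4R,5R,6S)-2-(4-methoxyphenyl)-5-methyl-6-(trimethylsilylethynyl)-1,3-dioxan-4-yl]acetamide
Product: 16 1-[(2R,4R,5R,6S)-2-(4-methoxyphenyl)-5-methyl-6-(trimethylsilylethynyl)-1,3-dioxan-4-yl]propan-2-one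
Conditions: MeMgBr, THF, 0 °C; NH4Cl (aq)
Reagents that add atoms: methylmagnesium bromide, C[Mg]Br
Why: Grignard addition to a Weinreb amide stops at the chelated adduct and should give the methyl ketone on work-up, the silylalkyne and acetal being inert.

Step 10
Reactants: 16 1-[(2R,4R,5R,6S)-2-(4-methoxyphenyl)-5-methyl-6-(trimethylsilylethynyl)-1,3-dioxan-4-yl]propan-2-one; 5 (S)-7-(tert-butyldimethylsilyloxy)-5-(methoxymethoxy)heptanal
Product: 18 C3–C17 aldol adduct (3-TBS ether; 5-MOM ether; 9-hydroxy-11-ketone; 13,15-O-arylidene acetal; C17 silylalkyne), via dicyclohexylboron enolate 17 (not isolated)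
Conditions: (c-C6H11)2BCl, Et3N, Et2O, −78 → 0 °C; then 5, −78 → −20 °C; MeOH, pH 7 buffer, H2O2
Reagents that add atoms: none
Why: Boron aldol of a β-alkoxy methyl ketone, in which kinetic enolisation on the methyl side and 1,5-anti induction from the β-acetal oxygen O13 should set C9.

Step 11
Reactants: 18 C3–C17 aldol adduct
Product: 19 C3–C17 9,11-syn diol (3-TBS ether; 5-MOM ether; 13,15-O-arylidene acetal; C17 silylalkyne)
Conditions: Et2BOMe, NaBH4, THF/MeOH, −78 °C; AcOH; MeOH azeotrope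
Reagents that add atoms: none
Why: Narasaka–Prasad reduction, in which external hydride attacks the diethylboron-chelated β-hydroxy ketone from the less hindered face of the half-chair, should give the 9,11-syn diol and set C11.

Step 12
Reactants: 19 C3–C17 9,11-syn diol
Product: 21 C3–C17 alkynyl pentaol (3,9,11,13,15-pentahydroxy; 5-MOM ether; terminal C16–C17 alkyne), via C17-silyl pentaol 20 (not isolated)
Conditions: CSA (cat.), MeOH, 0 °C → rt; then K2CO3, rt
Reagents that add atoms: none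
Why: Acid-catalysed methanolysis removes the arylidene acetal and the primary silyl ether while the MOM ether should survive catalytic acid at room temperature, and methanolic carbonate then cleaves the C(sp)–Si bond.

Step 13
Reactants: 21 C3–C17 alkynyl pentaol
Product: 22 C3–C17 alkyne penta-TBS ether (3,9,11,13,15-O-TBS; 5-MOM ether)
Conditions: TBSOTf (excess), 2,6-lutidine, CH2Cl2, −78 → 0 °C
Reagents that add atoms: tert-butyldimethylsilyl triflate, CC(C)(C)[Si](C)(C)OS(=O)(=O)C(F)(F)F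
Why: Exhaustive silylation with the silyl triflate installs the four secondary TBS ethers carried to the end and a primary one at C3 that can be removed selectively later.

Step 14
Reactants: 22 C3–C17 alkyne penta-TBS ether
Product: 24 C3–C17 (E)-vinyl iodide (3,9,11,13,15-O-TBS; 5-MOM ether; iodine on C17), via alkenylzirconocene 23 (not isolated)
Conditions: Cp2Zr(H)Cl, THF, rt; then I2, 0 °C
Reagents that add atoms: iodine, II
Why: Hydrozirconation is a syn addition that places zirconium on the terminal carbon, and iodinolysis with retention should give the (E)-vinyl iodide only.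

**Fragment C18–C28**

Step 15
Reactants: 25 (E)-pent-2-en-4-yn-1-ol
Product: 26 (E)-tert-butyldimethyl(pent-2-en-4-yn-1-yloxy)silane
Conditions: TBSCl, imidazole, CH2Cl2, 0 °C → rt
Reagents that add atoms: tert-butyldimethylsilyl chloride, CC(C)(C)[Si](C)(C)Cl
Why: Standard silylation masks the hydroxyl so that only the acetylide carbon is nucleophilic in step 17.

Step 16
Reactants: 27 (2R,3R)-butane-2,3-diol
Product: 29 (4R,5R)-4,5-dimethyl-1,3,2-dioxathiolane 2,2-dioxide, via cyclic sulfite 28 (not isolated)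
Conditions: SOCl2, CH2Cl2, reflux; then RuCl3·3H2O (cat.), NaIO4, MeCN/H2O, 0 °C
Reagents that add atoms: thionyl chloride, O=S(Cl)Cl; sodium periodate, [Na+].[O-]I(=O)(=O)=O
Why: Cyclic sulfite formation and ruthenium-catalysed oxidation to the cyclic sulfate activate the diol without breaking a C–O bond, so both stereocentres are retained.

Step 17
Reactants: 26 (E)-tert-butyldimethyl(pent-2-en-4-yn-1-yloxy)silane; 29 (4R,5R)-4,5-dimethyl-1,3,2-dioxathiolane 2,2-dioxide
Product: 32 (2E,6R,7R)-6-methyloct-2-en-4-yne-1,7-diol, via lithium acetylide 30 (not isolated), via lithium alkyl sulfate 31 (not isolated)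
Conditions: 26, n-BuLi, THF, −78 °C; then 29, −78 °C → rt; then 2 M H2SO4 (aq)/THF, rt
Reagents that add atoms: none
Why: SN2 opening of the C2-symmetric cyclic sulfate by the acetylide inverts the attacked carbon (C26) and leaves C27 untouched, so the 26R,27R pair follows from the diol, and aqueous acid then hydrolyses the alkyl sulfate and the silyl ether.

Step 18
Reactants: 32 (2E,6R,7R)-6-methyloct-2-en-4-yne-1,7-diol
Product: 33 (2E,4E,6R,7R)-6-methylocta-2,4-diene-1,7-diol
Conditions: LiAlH4, THF, 0 °C → reflux; Rochelle salt (aq)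
Reagents that add atoms: none
Why: Alkoxide-directed trans-hydroalumination of the conjugated enyne followed by protonolysis should give the (E)-alkene and complete the E,E-diene.

Step 19
Reactants: 33 (2E,4E,6R,7R)-6-methylocta-2,4-diene-1,7-diol
Product: 34 (2E,4E,6R,7R)-7-hydroxy-6-methylocta-2,4-dienal
Conditions: MnO2, CH2Cl2, rt
Reagents that add atoms: none
Why: MnO2 oxidises only the allylic primary alcohol and leaves the saturated secondary C27 hydroxyl.

Step 20
Reactants: 34 (2E,4E,6R,7R)-7-hydroxy-6-methylocta-2,4-dienal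
Product: 35 (2R,3R,4E,6E,8E)-9-iodo-3-methylnona-4,6,8-trien-2-ol
Conditions: CrCl2, CHI3, THF/1,4-dioxane, 0 °C → rt, dark
Reagents that add atoms: iodoform, IC(I)I
Why: Takai olefination, in which the geminal dichromium species from CHI3 and divalent chromium adds to the aldehyde and eliminates to the (E)-iodoalkene, tolerates the free hydroxyl.

Step 21
Reactants: 35 (2R,3R,4E,6E,8E)-9-iodo-3-methylnona-4,6,8-trien-2-ol; 36 (E)-1,2-bis(tributylstannyl)ethene
Product: 37 (2R,3R,4E,6E,8E,10E)-3-methyl-11-(tributylstannyl)undeca-4,6,8,10-tetraen-2-ol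
Conditions: 36 (4 equiv), PdCl2(MeCN)2 (cat.), DMF, rt, dark
Reagents that add atoms: none
Why: Stille coupling with an excess of the bis-stannane should give mono-coupling with retention of all olefin geometries, adding C18–C19 and leaving a terminal stannane.

**Union and end game**

Step 22
Reactants: 24 C3–C17 (E)-vinyl iodide; 37 (2R,3R,4E,6E,8E,10E)-3-methyl-11-(tributylstannyl)undeca-4,6,8,10-tetraen-2-ol
Product: 38 C3–C28 pentaene alcohol (3,9,11,13,15-O-TBS; 5-MOM ether; free C27 hydroxyl)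
Conditions: PdCl2(MeCN)2 (cat.), i-Pr2NEt, DMF/THF, rt, dark
Reagents that add atoms: none
Why: Stille coupling (oxidative addition of zerovalent palladium into the vinyl iodide, transmetalation, reductive elimination) forms C17–C18 with retention of geometry under neutral conditions that tolerate the free hydroxyl.

Step 23
Reactants: 38 C3–C28 pentaene alcohol; 39 2-bromopropanoyl bromide
Product: 40 C27 2-bromopropanoate of 38 (bromide-bearing carbon as both epimers)
Conditions: pyridine, CH2Cl2, −20 → 0 °C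
Reagents that add atoms: none
Why: Acylation of the only free hydroxyl by the acid bromide installs the α-bromo ester, and the bromide epimers need not be separated because both give the same enolate.

Step 24
Reactants: 40 C27 2-bromopropanoate of 38
Product: 41 C3 primary alcohol (9,11,13,15-O-TBS; 5-MOM ether; C27 2-bromopropanoate)
Conditions: HF·pyridine, pyridine, THF, 0 °C
Reagents that add atoms: none
Why: Buffered fluoride cleaves the unhindered primary TBS ether much faster than the four secondary ones and should not touch the α-bromo ester or the pentaene.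

Step 25
Reactants: 41 C3 primary alcohol
Product: 42 C3 aldehyde (9,11,13,15-O-TBS; 5-MOM ether; C27 2-bromopropanoate)
Conditions: Dess–Martin periodinane, NaHCO3, CH2Cl2, 0 °C → rt
Reagents that add atoms: none
Why: Dess–Martin oxidation under bicarbonate buffer gives the β-alkoxy aldehyde under non-basic conditions that should avoid loss of the C5 MOM ether by elimination.

Step 26
Reactants: 42 C3 aldehyde
Product: 44 macrolactone with free C3 hydroxyl (5-MOM ether; 9,11,13,15-O-TBS), via samarium enolate 43 (not isolated)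
Conditions: SmI2 (4 equiv), THF, −78 → −20 °C, slow addition of 42 (final ca. 1 mM); NH4Cl (aq)
Reagents that add atoms: none
Why: Samarium-mediated intramolecular Reformatsky (macro-aldol) reaction: two single-electron transfers from samarium diiodide cleave the C–Br bond and give the trivalent samarium ester enolate, identical from both bromide epimers, which adds to the C3 aldehyde. The 28-membered lactone (C1–C27 plus the ring oxygen) closes through this C2–C3 bond formation, an exo-trig attack on the aldehyde carbon, with the oxophilic samarium bridging enolate and aldehyde oxygens as a template and high dilution suppressing intermolecular aldol. At C2 and C3 the Z(O)-enolate reacting through a chair six-membered transition state should give the 2,3-syn pair. C3 relative to C5 is set by chelation of samarium between the aldehyde oxygen and the C5 MOM oxygens, which exposes the carbonyl face anti to the C6 chain and should give 3,5-anti and hence 2S,3R. The step needs C–Br reduction to be faster than reduction of the aldehyde or the pentaene, which the easily reduced α-bromo ester secures at low temperature in THF without additives; the closest known reactions are samarium diiodide Reformatsky closures of medium and large lactones. The syn/anti outcome at C2 is the least secure element.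

Step 27
Reactants: 44 macrolactone with free C3 hydroxyl
Product: 46 macrolactone 3,5-diol (9,11,13,15-O-TBS), via bipyridinium salt 45 (not isolated)
Conditions: TMSOTf, 2,2′-bipyridyl, CH2Cl2, 0 °C; then H2O, rt
Reagents that add atoms: none
Why: The silyl triflate–bipyridyl system converts the MOM acetal into an N-(alkoxymethyl)bipyridinium salt under buffered aprotic conditions (the C3 hydroxyl being silylated in passing), and water then hydrolyses the salt and the TMS ether, so no free acid is present to ionise the allylic C15–O bond.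

Step 28
Reactants: 46 macrolactone 3,5-diol
Product: 47 target macrolide CNP0245606.1
Conditions: HF·pyridine, pyridine, THF, 0 °C → rt
Reagents that add atoms: none
Why: Fluoride-driven cleavage of the four secondary silyl ethers under pyridine buffering is the usual mild end game for polyene macrolides and should leave the lactone, the β-hydroxy ester and the pentaene intact.

**Compound list**
1 | 3-(tert-butyldimethylsilyloxy)propanal | CC(C)(C)[Si](C)(C)OCCC=O | starting material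
2 | diisopinocampheylborinate of alcohol 3 | CC(C)(C)[Si](C)(C)OCC[C@H](CC=C)OB([C@@H]1C[C@@H]2C[C@H]([C@H]1C)C2(C)C)[C@@H]1C[C@@H]2C[C@H]([C@H]1C)C2(C)C | intermediate
3 | (S)-1-(tert-butyldimethylsilyloxy)hex-5-en-3-ol | CC(C)(C)[Si](C)(C)OCC[C@@H](O)CC=C | intermediate
4 | (S)-1-(tert-butyldimethylsilyloxy)-3-(methoxymethoxy)hex-5-ene | CC(C)(C)[Si](C)(C)OCC[C@@H](OCOC)CC=C | intermediate
5 | (S)-7-(tert-butyldimethylsilyloxy)-5-(methoxymethoxy)heptanal (C3–C9) | CC(C)(C)[Si](C)(C)OCC[C@@H](OCOC)CCCC=O | intermediate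
6 | (S)-4-benzyl-3-propanoyloxazolidin-2-one | CCC(=O)N1[C@@H](Cc2ccccc2)COC1=O | starting material
7 | 3-(trimethylsilyl)prop-2-ynal | C[Si](C)(C)C#CC=O | starting material
8 | Z-dibutylboron enolate of 6 | C/C=C(\OB(CCCC)CCCC)N1[C@@H](Cc2ccccc2)COC1=O | intermediate
9 | (4S)-4-benzyl-3-[(2S,3S)-3-hydroxy-2-methyl-5-(trimethylsilyl)pent-4-ynoyl]oxazolidin-2-one | O=C(N1[C@@H](Cc2ccccc2)COC1=O)[C@@H](C)[C@H](O)C#C[Si](C)(C)C | intermediate
10 | (2S,3S)-3-hydroxy-N-methoxy-N,2-dimethyl-5-(trimethylsilyl)pent-4-ynamide | CON(C)C(=O)[C@@H](C)[C@H](O)C#C[Si](C)(C)C | intermediate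
11 | N-methoxy-N-methylacetamide | CON(C)C(C)=O | starting material
12 | lithium enolate of 11 | [Li]OC(=C)N(C)OC | intermediate
13 | (4S,5S)-5-hydroxy-N-methoxy-N,4-dimethyl-3-oxo-7-(trimethylsilyl)hept-6-ynamide | CON(C)C(=O)CC(=O)[C@@H](C)[C@H](O)C#C[Si](C)(C)C | intermediate
14 | (3R,4R,5S)-3,5-dihydroxy-N-methoxy-N,4-dimethyl-7-(trimethylsilyl)hept-6-ynamide | CON(C)C(=O)C[C@@H](O)[C@@H](C)[C@H](O)C#C[Si](C)(C)C | intermediate
15 | N-methoxy-N-methyl-2-[(2R,4R,5R,6S)-2-(4-methoxyphenyl)-5-methyl-6-(trimethylsilylethynyl)-1,3-dioxan-4-yl]acetamide | CON(C)C(=O)C[C@@H]1[C@@H](C)[C@@H](C#C[Si](C)(C)C)O[C@H](c2ccc(OC)cc2)O1 | intermediate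
16 | 1-[(2R,4R,5R,6S)-2-(4-methoxyphenyl)-5-methyl-6-(trimethylsilylethynyl)-1,3-dioxan-4-yl]propan-2-one (C10–C17) | CC(=O)C[C@@H]1[C@@H](C)[C@@H](C#C[Si](C)(C)C)O[C@H](c2ccc(OC)cc2)O1 | intermediate
17 | dicyclohexylboron enolate of 16 | C=C(OB(C1CCCCC1)C1CCCCC1)C[C@@H]1[C@@H](C)[C@@H](C#C[Si](C)(C)C)O[C@H](c2ccc(OC)cc2)O1 | intermediate
18 | C3–C17 aldol adduct (9-hydroxy-11-ketone) | CC(C)(C)[Si](C)(C)OCC[C@@H](OCOC)CCC[C@H](O)CC(=O)C[C@@H]1[C@@H](C)[C@@H](C#C[Si](C)(C)C)O[C@H](c2ccc(OC)cc2)O1 | intermediate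
19 | C3–C17 9,11-syn diol | CC(C)(C)[Si](C)(C)OCC[C@@H](OCOC)CCC[C@H](O)C[C@H](O)C[C@@H]1[C@@H](C)[C@@H](C#C[Si](C)(C)C)O[C@H](c2ccc(OC)cc2)O1 | intermediate
20 | C17-silyl pentaol | OCC[C@@H](OCOC)CCC[C@H](O)C[C@H](O)C[C@@H](O)[C@@H](C)[C@H](O)C#C[Si](C)(C)C | intermediate
21 | C3–C17 alkynyl pentaol | OCC[C@@H](OCOC)CCC[C@H](O)C[C@H](O)C[C@@H](O)[C@@H](C)[C@H](O)C#C | intermediate
22 | C3–C17 alkyne penta-TBS ether | CC(C)(C)[Si](C)(C)OCC[C@@H](OCOC)CCC[C@H](O[Si](C)(C)C(C)(C)C)C[C@H](O[Si](C)(C)C(C)(C)C)C[C@@H](O[Si](C)(C)C(C)(C)C)[C@@H](C)[C@H](O[Si](C)(C)C(C)(C)C)C#C | intermediate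
23 | C17 alkenylzirconocene chloride | CC(C)(C)[Si](C)(C)OCC[C@@H](OCOC)CCC[C@H](O[Si](C)(C)C(C)(C)C)C[C@H](O[Si](C)(C)C(C)(C)C)C[C@@H](O[Si](C)(C)C(C)(C)C)[C@@H](C)[C@H](O[Si](C)(C)C(C)(C)C)/C=C/[Zr](Cl)(C1C=CC=C1)C1C=CC=C1 | intermediate
24 | C3–C17 (E)-vinyl iodide | CC(C)(C)[Si](C)(C)OCC[C@@H](OCOC)CCC[C@H](O[Si](C)(C)C(C)(C)C)C[C@H](O[Si](C)(C)C(C)(C)C)C[C@@H](O[Si](C)(C)C(C)(C)C)[C@@H](C)[C@H](O[Si](C)(C)C(C)(C)C)/C=C/I | intermediate
25 | (E)-pent-2-en-4-yn-1-ol | C#C/C=C/CO | starting material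
26 | (E)-tert-butyldimethyl(pent-2-en-4-yn-1-yloxy)silane | C#C/C=C/CO[Si](C)(C)C(C)(C)C | intermediate
27 | (2R,3R)-butane-2,3-diol | C[C@@H](O)[C@@H](C)O | starting material
28 | (4R,5R)-4,5-dimethyl-1,3,2-dioxathiolane 2-oxide | C[C@H]1OS(=O)O[C@@H]1C | intermediate
29 | (4R,5R)-4,5-dimethyl-1,3,2-dioxathiolane 2,2-dioxide | C[C@H]1OS(=O)(=O)O[C@@H]1C | intermediate
30 | lithium acetylide of 26 | [Li]C#C/C=C/CO[Si](C)(C)C(C)(C)C | intermediate
31 | lithium (2R,3R,6E)-8-(tert-butyldimethylsilyloxy)-3-methyloct-6-en-4-yn-2-yl sulfate | CC(C)(C)[Si](C)(C)OC/C=C/C#C[C@@H](C)[C@@H](C)OS(=O)(=O)O[Li] | intermediate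
32 | (2E,6R,7R)-6-methyloct-2-en-4-yne-1,7-diol | OC/C=C/C#C[C@@H](C)[C@@H](C)O | intermediate
33 | (2E,4E,6R,7R)-6-methylocta-2,4-diene-1,7-diol | OC/C=C/C=C/[C@@H](C)[C@@H](C)O | intermediate
34 | (2E,4E,6R,7R)-7-hydroxy-6-methylocta-2,4-dienal | O=C/C=C/C=C/[C@@H](C)[C@@H](C)O | intermediate
35 | (2R,3R,4E,6E,8E)-9-iodo-3-methylnona-4,6,8-trien-2-ol | I/C=C/C=C/C=C/[C@@H](C)[C@@H](C)O | intermediate
36 | (E)-1,2-bis(tributylstannyl)ethene | CCCC[Sn](CCCC)(CCCC)/C=C/[Sn](CCCC)(CCCC)CCCC | starting material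
37 | (2R,3R,4E,6E,8E,10E)-3-methyl-11-(tributylstannyl)undeca-4,6,8,10-tetraen-2-ol | CCCC[Sn](CCCC)(CCCC)/C=C/C=C/C=C/C=C/[C@@H](C)[C@@H](C)O | intermediate
38 | C3–C28 pentaene alcohol | CC(C)(C)[Si](C)(C)OCC[C@@H](OCOC)CCC[C@H](O[Si](C)(C)C(C)(C)C)C[C@H](O[Si](C)(C)C(C)(C)C)C[C@@H](O[Si](C)(C)C(C)(C)C)[C@@H](C)[C@H](O[Si](C)(C)C(C)(C)C)/C=C/C=C/C=C/C=C/C=C/[C@@H](C)[C@@H](C)O | intermediate
39 | 2-bromopropanoyl bromide | CC(Br)C(Br)=O | starting material
40 | C27 2-bromopropanoate with C3 TBS ether | CC(C)(C)[Si](C)(C)OCC[C@@H](OCOC)CCC[C@H](O[Si](C)(C)C(C)(C)C)C[C@H](O[Si](C)(C)C(C)(C)C)C[C@@H](O[Si](C)(C)C(C)(C)C)[C@@H](C)[C@H](O[Si](C)(C)C(C)(C)C)/C=C/C=C/C=C/C=C/C=C/[C@@H](C)[C@@H](C)OC(=O)C(C)Br | intermediate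
41 | C3 alcohol with C27 2-bromopropanoate | OCC[C@@H](OCOC)CCC[C@H](O[Si](C)(C)C(C)(C)C)C[C@H](O[Si](C)(C)C(C)(C)C)C[C@@H](O[Si](C)(C)C(C)(C)C)[C@@H](C)[C@H](O[Si](C)(C)C(C)(C)C)/C=C/C=C/C=C/C=C/C=C/[C@@H](C)[C@@H](C)OC(=O)C(C)Br | intermediate
42 | C3 aldehyde with C27 2-bromopropanoate (key-step precursor) | O=CC[C@@H](OCOC)CCC[C@H](O[Si](C)(C)C(C)(C)C)C[C@H](O[Si](C)(C)C(C)(C)C)C[C@@H](O[Si](C)(C)C(C)(C)C)[C@@H](C)[C@H](O[Si](C)(C)C(C)(C)C)/C=C/C=C/C=C/C=C/C=C/[C@@H](C)[C@@H](C)OC(=O)C(C)Br | intermediate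
43 | samarium Z(O)-enolate of 42 | O=CC[C@@H](OCOC)CCC[C@H](O[Si](C)(C)C(C)(C)C)C[C@H](O[Si](C)(C)C(C)(C)C)C[C@@H](O[Si](C)(C)C(C)(C)C)[C@@H](C)[C@H](O[Si](C)(C)C(C)(C)C)/C=C/C=C/C=C/C=C/C=C/[C@@H](C)[C@@H](C)O/C(O[Sm](I)I)=C/C | intermediate
44 | macrolactone with free C3 hydroxyl (5-MOM; four TBS) | C[C@H]1[C@H](O[Si](C)(C)C(C)(C)C)/C=C/C=C/C=C/C=C/C=C/[C@@H](C)[C@@H](C)OC(=O)[C@@H](C)[C@H](O)C[C@@H](OCOC)CCC[C@H](O[Si](C)(C)C(C)(C)C)C[C@H](O[Si](C)(C)C(C)(C)C)C[C@H]1O[Si](C)(C)C(C)(C)C | intermediate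
45 | N-(C5-oxymethyl)-2,2′-bipyridinium triflate of the 3-O-TMS macrolactone | C[C@H]1[C@H](O[Si](C)(C)C(C)(C)C)/C=C/C=C/C=C/C=C/C=C/[C@@H](C)[C@@H](C)OC(=O)[C@@H](C)[C@H](O[Si](C)(C)C)C[C@@H](OC[n+]2ccccc2-c2ccccn2)CCC[C@H](O[Si](C)(C)C(C)(C)C)C[C@H](O[Si](C)(C)C(C)(C)C)C[C@H]1O[Si](C)(C)C(C)(C)C.[O-]S(=O)(=O)C(F)(F)F | intermediate
46 | macrolactone 3,5-diol (four TBS) | C[C@H]1[C@H](O[Si](C)(C)C(C)(C)C)/C=C/C=C/C=C/C=C/C=C/[C@@H](C)[C@@H](C)OC(=O)[C@@H](C)[C@H](O)C[C@@H](O)CCC[C@H](O[Si](C)(C)C(C)(C)C)C[C@H](O[Si](C)(C)C(C)(C)C)C[C@H]1O[Si](C)(C)C(C)(C)C | intermediate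
47 | CNP0245606.1 (2S,3R,5S,9S,11S,13R,14R,15R,26R,27R; 16E,18E,20E,22E,24E) | C[C@H]1[C@H](O)/C=C/C=C/C=C/C=C/C=C/[C@@H](C)[C@@H](C)OC(=O)[C@@H](C)[C@H](O)C[C@@H](O)CCC[C@H](O)C[C@H](O)C[C@H]1O | target

**Totals**
Total step count: 28. Longest linear sequence: 18 steps (steps 4–14 and 22–28, from 6 and 7 to 47).

**Steps most likely to fail**

1. Step 26. The samarium enolate may be protonated or may add to a second molecule before it reaches the remote aldehyde, and facial control at C2/C3 across a 28-membered ring may be poor. Fallback (sets out from 24, returns at 44): set C2 and C3 by an auxiliary-controlled intermolecular aldol and close the ring at the ester oxygen. Buffered HF·pyridine frees the primary alcohol F1 from 24, and Dess–Martin oxidation gives the aldehyde F2. An Evans syn aldol with enolate 8 (from imide 6, Bu2BOTf, Et3N) gives the imide adduct F3, which is silylated (TESOTf, 2,6-lutidine) to the TES ether F4 and hydrolysed (LiOH, H2O2) to the carboxylic acid F5. Stille coupling of F5 with stannane 37 (PdCl2(MeCN)2, i-Pr2NEt, DMF) gives the seco acid F6. Yamaguchi macrolactonisation (2,4,6-trichlorobenzoyl chloride, Et3N; DMAP, toluene, high dilution) gives the C3-TES macrolactone F7, and brief buffered HF·pyridine at 0 °C removes the secondary TES ether in preference to TBS to give 44.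

2. Step 27. The activated oxymethyl unit on O5 may be captured by the neighbouring C3 oxygen to give a cyclic methylene acetal, or the Lewis-acidic silyl triflate may ionise the allylic C15–O bond of the pentaene. Fallback (sets out from 44, returns at 47): protect first and cleave at low temperature by a different mechanism. TBSOTf and 2,6-lutidine give the C3 TBS ether F8; Me2BBr in CH2Cl2 at −78 °C cleaves the MOM ether through a bromomethyl ether that is hydrolysed on work-up (NaHCO3, THF/H2O) to the C5 alcohol F9; one buffered HF·pyridine treatment then removes all five silyl ethers and gives 47.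

3. Step 20. Addition and elimination of the chromium carbenoid may give poor E/Z selectivity at the new C20–C21 bond of a conjugated aldehyde, and the isomeric iodotrienes are hard to separate. Fallback (sets out from 34, returns at 35): make the terminal iodoalkene by alkyne hydrometalation. Ohira–Bestmann homologation of 34 (dimethyl (1-diazo-2-oxopropyl)phosphonate, K2CO3, MeOH) gives the dienyne alcohol F10. Excess Cp2Zr(H)Cl converts it into the zirconium alkoxide alkenylzirconocene F11 by syn addition, and I2 followed by aqueous work-up gives the all-E iodide 35.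

**Further compounds**
F1 | step 26 | C3 primary alcohol of the C3–C17 vinyl iodide | OCC[C@@H](OCOC)CCC[C@H](O[Si](C)(C)C(C)(C)C)C[C@H](O[Si](C)(C)C(C)(C)C)C[C@@H](O[Si](C)(C)C(C)(C)C)[C@@H](C)[C@H](O[Si](C)(C)C(C)(C)C)/C=C/I
F2 | step 26 | C3 aldehyde of the C3–C17 vinyl iodide | O=CC[C@@H](OCOC)CCC[C@H](O[Si](C)(C)C(C)(C)C)C[C@H](O[Si](C)(C)C(C)(C)C)C[C@@H](O[Si](C)(C)C(C)(C)C)[C@@H](C)[C@H](O[Si](C)(C)C(C)(C)C)/C=C/I
F3 | step 26 | Evans syn-aldol imide adduct (C1–C17; free C3 hydroxyl) | O=C(N1[C@@H](Cc2ccccc2)COC1=O)[C@@H](C)[C@H](O)C[C@@H](OCOC)CCC[C@H](O[Si](C)(C)C(C)(C)C)C[C@H](O[Si](C)(C)C(C)(C)C)C[C@@H](O[Si](C)(C)C(C)(C)C)[C@@H](C)[C@H](O[Si](C)(C)C(C)(C)C)/C=C/I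
F4 | step 26 | C3 TES ether of the imide adduct | O=C(N1[C@@H](Cc2ccccc2)COC1=O)[C@@H](C)[C@H](O[Si](CC)(CC)CC)C[C@@H](OCOC)CCC[C@H](O[Si](C)(C)C(C)(C)C)C[C@H](O[Si](C)(C)C(C)(C)C)C[C@@H](O[Si](C)(C)C(C)(C)C)[C@@H](C)[C@H](O[Si](C)(C)C(C)(C)C)/C=C/I
F5 | step 26 | C1 carboxylic acid (C1–C17 vinyl iodide; C3 TES ether) | OC(=O)[C@@H](C)[C@H](O[Si](CC)(CC)CC)C[C@@H](OCOC)CCC[C@H](O[Si](C)(C)C(C)(C)C)C[C@H](O[Si](C)(C)C(C)(C)C)C[C@@H](O[Si](C)(C)C(C)(C)C)[C@@H](C)[C@H](O[Si](C)(C)C(C)(C)C)/C=C/I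
F6 | step 26 | seco acid (C1–C28 pentaene; free C27 hydroxyl; C3 TES ether) | OC(=O)[C@@H](C)[C@H](O[Si](CC)(CC)CC)C[C@@H](OCOC)CCC[C@H](O[Si](C)(C)C(C)(C)C)C[C@H](O[Si](C)(C)C(C)(C)C)C[C@@H](O[Si](C)(C)C(C)(C)C)[C@@H](C)[C@H](O[Si](C)(C)C(C)(C)C)/C=C/C=C/C=C/C=C/C=C/[C@@H](C)[C@@H](C)O
F7 | step 26 | macrolactone with C3 TES ether | C[C@H]1[C@H](O[Si](C)(C)C(C)(C)C)/C=C/C=C/C=C/C=C/C=C/[C@@H](C)[C@@H](C)OC(=O)[C@@H](C)[C@H](O[Si](CC)(CC)CC)C[C@@H](OCOC)CCC[C@H](O[Si](C)(C)C(C)(C)C)C[C@H](O[Si](C)(C)C(C)(C)C)C[C@H]1O[Si](C)(C)C(C)(C)C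
F8 | step 27 | macrolactone with C3 TBS ether and C5 MOM ether | C[C@H]1[C@H](O[Si](C)(C)C(C)(C)C)/C=C/C=C/C=C/C=C/C=C/[C@@H](C)[C@@H](C)OC(=O)[C@@H](C)[C@H](O[Si](C)(C)C(C)(C)C)C[C@@H](OCOC)CCC[C@H](O[Si](C)(C)C(C)(C)C)C[C@H](O[Si](C)(C)C(C)(C)C)C[C@H]1O[Si](C)(C)C(C)(C)C
F9 | step 27 | macrolactone with free C5 hydroxyl and five TBS ethers | C[C@H]1[C@H](O[Si](C)(C)C(C)(C)C)/C=C/C=C/C=C/C=C/C=C/[C@@H](C)[C@@H](C)OC(=O)[C@@H](C)[C@H](O[Si](C)(C)C(C)(C)C)C[C@@H](O)CCC[C@H](O[Si](C)(C)C(C)(C)C)C[C@H](O[Si](C)(C)C(C)(C)C)C[C@H]1O[Si](C)(C)C(C)(C)C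
F10 | step 20 | (2R,3R,4E,6E)-3-methylnona-4,6-dien-8-yn-2-ol | C#C/C=C/C=C/[C@@H](C)[C@@H](C)O
F11 | step 20 | zirconium alkoxide alkenylzirconocene of F10 | Cl[Zr](/C=C/C=C/C=C/[C@@H](C)[C@@H](C)O[Zr](Cl)(C1C=CC=C1)C1C=CC=C1)(C1C=CC=C1)C1C=CC=C1
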